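The numbers in the tables were generated by integration for substances that don't exist; the scatter is artificial.

**Odd rise.** Raising c_Z from 0.40 M in alpha to 0.60 M in epsilon, at 0.80 equiv of L in both, lifted the share of J among J, Q and D (the selectivity to J) from 49.8% to 55.4% at the last readings. Z takes up L stepwise: J holds one, Q two, D 3.

| setting | alpha | delta | epsilon | ash | larch | maple | alder |
|---|---|---|---|---|---|---|---|
| Z | 0.40 M | 0.27 M | 0.60 M | 0.40 M | 0.40 M | 0.40 M | 0.40 M |
| L | 0.80 equiv | 0.80 equiv | 0.80 equiv | 0.800 equiv | 0.800 equiv | 0.800 equiv | 0.800 equiv (fed, over 1.60 h) |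
| remark | run made earlier | run made earlier | run made earlier | a closed flask charged with all of it at once and left for 2.0 h | a single well-mixed tank run continuously and read at steady state, 2.0 h in it on average | one stirred flow tank at steady state, fed with the mixture as stated, mean residence time 6.00 h | all but L at the start; L goes in evenly over 1.60 h, the run ends at 2.0 h |
| time |  |  |  | 2.0 h |  |  | 2.0 h |

- alpha (time / min: J / %, Q / %, D / %): 5.00: 23.4, 2.3, 0.9; 15.0: 27.5, 7.0, 5.0; 25.0: 26.0, 7.2, 9.5; 40.0: 24.3, 7.3, 13.1; 60.0: 21.8, 8.2, 13.4; 80.0: 21.6, 6.8, 15.0
- delta (time / min: J / %, Q / %, D / %): 6.00: 19.5, 2.1, 1.4; 10.0: 22.8, 4.0, 1.2; 15.0: 24.6, 4.5, 2.7; 25.0: 23.3, 6.4, 6.7; 40.0: 21.4, 6.3, 8.9; 80.0: 18.2, 5.9, 14.7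
- epsilon (time / min: J / %, Q / %, D / %): 6.00: 28.9, 5.0, 2.6; 10.0: 30.7, 7.2, 4.9; 15.0: 30.5, 8.2, 7.3; 25.0: 28.3, 7.8, 10.2; 40.0: 28.1, 8.5, 10.9; 80.0: 26.2, 8.2, 12.9

(standard deviation of a reading: 0.5 percentage points)

- the stated concentrations are those of everything mixed, before any reaction; amounts are the same in each set-up
- the earlier runs were read with a standard deviation of 0.5 percentage points
- the feed brings no volume worth counting
- the earlier runs were made in a closed, stirred flask

- order of the set-ups by the share of J in all that became J or Q or D, at the outlet or at the end, highest first (ash / larch / maple / alder)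
- share of J in all that became J or Q or D, at the outlet or at the end, ash
- share of J in all that became J or Q or D, at the outlet or at the end, larch
- share of J in all that became J or Q or D, at the outlet or at the end, maple
- share of J in all that became J or Q or D, at the outlet or at the end, alder

That rise looked wrong. If every step joins L to one partner, c_Z at fixed equivalents rescales time, and the share at the end of L's uptake stays the same.

**Reading slope.** I counted the L bound in alpha at its last reading, 80.2% of Z, so L, the limiting reagent, had been taken up as far as the readings tell. Delta stood at 74.1%, so I dropped it. On log axes, as on a Bode plot, c_Z climbed 0.176 decades and the share 0.0463. The slope, decades of share per decade of c_Z, read 0.264, and it carries the scatter of the readings. Some clock in the flask seemed not to scale with c_Z.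

**My reckoning.** A step between two partners speeds up with c_Z, so I treated a slower pace of L as a lower c_Z. Alder's feed is 4.52 times slower than alpha's uptake over its first 15.0 min. Going down the slope gave me 33.4% for alder. I claimed nothing for the tanks, which receive fresh Z.

**The forecast.** It gave ash > alder > larch > maple, with 48.5%, 37%, 25% and 43% in the order asked, holding that “anything that holds L low hurts J”. Its alder stood above mine.

**The result.** The order was ash > larch > alder > maple, with 50.0%, 37.6%, 29.2% and 31.9%.

    L + Q → D (k = 0.0110 L mol⁻¹ s⁻¹)
    Z ⇌ E (K = 9.00, k = 0.00140 s⁻¹)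
    L + J → Q (k = 0.00350 L mol⁻¹ s⁻¹)
    Z + L → J (k = 0.00510 L mol⁻¹ s⁻¹)

Alder came 1.5 percentage points below my figure and 11 points below the forecast. At 1.00 h alder held E at 78.7% of the Z charged, Z at 6.75% and J at 8.99%. At 1.60 h, the end of the feed, alder held L at 40.8% of its charge and D at 10.9% of the Z charged; at 2.00 h it held L at 24.4% of its charge and D at 15.5% of the Z charged. In ash, Z → E ran beside Z + L → J, its forward rate 0.86 of that step's at the start.

**Next flask.** For ash's recipe at 1.0 M of Z, equivalents and time held, the slope taken up from alpha's last share gave 63.4%. The computed share was 63.0%.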